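The route rests on opening ring C at C3–C4 and O1–C2. In the target, ring C holds the array O1–C2H=C3–C4=O, a vinylogous ester in which C3 bears ring B and C2 is unsubstituted. C2–C3 plus ring B can therefore come from an arylacetaldehyde enamine, and C4 plus ring A from an ortho-acetoxybenzoyl chloride. In one flask the β-carbon of enamine 6 is acylated by acid chloride 3 (C3–C4), the acetate is taken off, and the phenoxide attacks C2 and displaces morpholine (O1–C2), giving isoflavone 10. Precursor 3 is 2-acetoxy-4,6-dimethoxybenzoyl chloride; 6 is the E-morpholine enamine of 4-methoxyphenylacetaldehyde. The C6 chain follows by Claisen rearrangement and cross-metathesis.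

Key step: step 4

Remark: compound 1 (4,6-dimethoxysalicylic acid) is assumed to be a catalogue chemical. Methyl ethers are used on O5, O7 and O4' because the peri 5-OMe can be removed selectively by chelation and the other two can be cleaved at the 6-allyl stage, before the acid-sensitive allylic alcohol exists.

Step 1
Reactants: 1 2-hydroxy-4,6-dimethoxybenzoic acid
Product: 2 2-acetoxy-4,6-dimethoxybenzoic acid
Conditions: Ac2O, pyridine, DMAP (cat.), CH2Cl2, 0 °C to rt; then H2O, cold dilute HCl work-up
Reagents that add atoms: acetic anhydride, CC(=O)OC(C)=O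
Why: O-acetylation of a salicylic acid (aspirin-type acylation with Ac2O/pyridine); the water quench hydrolyses any mixed anhydride, and the mild, non-acidic conditions avoid decarboxylation of the electron-rich acid.

Step 2
Reactants: 2 2-acetoxy-4,6-dimethoxybenzoic acid
Product: 3 2-acetoxy-4,6-dimethoxybenzoyl chloride
Conditions: (COCl)2, DMF (cat.), CH2Cl2, 0 °C to rt; concentrate, use crude
Reagents that add atoms: oxalyl chloride, O=C(Cl)C(Cl)=O
Why: acid chloride formation through the chloroiminium species from oxalyl chloride and catalytic DMF; the aryl acetate and methyl ethers are inert to these conditions at room temperature.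

Step 3
Reactants: 4 4-methoxyphenylacetaldehyde; 5 morpholine
Product: 6 (E)-4-[2-(4-methoxyphenyl)ethenyl]morpholine
Conditions: toluene, Dean–Stark, reflux; excess amine stripped in vacuo
Reagents that add atoms: none
Why: enamine condensation of an enolisable aldehyde with a secondary amine, driven by azeotropic removal of water; conjugation with the anisyl ring makes the trans (E) β-aminostyrene the thermodynamic product.

Step 4
Reactants: 3 2-acetoxy-4,6-dimethoxybenzoyl chloride; 6 (E)-4-[2-(4-methoxyphenyl)ethenyl]morpholine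
Product: 10 genistein trimethyl ether (5,7-dimethoxy-3-(4-methoxyphenyl)-4H-chromen-4-one), via enaminone acetate 7 (not isolated), via hydroxy enaminone 8 (not isolated), via 2-morpholinoisoflavanone 9 (not isolated)
Conditions: Et3N, CH2Cl2, 0 °C to rt; then K2CO3 (cat.), MeOH, rt; then AcOH, 50 °C
Reagents that add atoms: none
Why: The nucleophilic β-carbon of 6 adds to the aroyl chloride and Et3N deprotonates the iminium salt, giving enaminone 7 with ring B already on the future C3 (bond C3–C4); methanolysis of the aryl acetate then frees phenol 8, whose oxygen adds to the aminomethylene carbon to give N,O-acetal 9, and acid-assisted loss of morpholine leaves the chromone (bond O1–C2). The closest known chemistry is the Stork acylation of enamines by acid chlorides, used with O-acetylsalicyloyl chlorides to make chromones, together with the ring closure of 2-hydroxyaryl enaminones that underlies the formamide acetal isoflavone synthesis. Ring C closes by a 6-endo-trig oxa-Michael addition followed by elimination, an addition–elimination at a vinylogous amide. No stereocentre remains, since the two sp3 carbons of 9 become C2=C3 again. The step needs acylation at carbon, not nitrogen, and closure through the right oxygen: the tertiary enamine can only be N-acylated reversibly, the acetate survives the amine-free acylation stage and is removed only when methanol and carbonate are added, and of the two ortho oxygens only the acetoxy one can be unmasked to reach C2. Partial hydrolysis of 7 to the formyl ketone would do no harm, because that compound cyclises and dehydrates to 10 as well.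

Step 5
Reactants: 10 genistein trimethyl ether
Product: 11 5-hydroxy-7-methoxy-3-(4-methoxyphenyl)-4H-chromen-4-one
Conditions: BCl3 (1 M in CH2Cl2), CH2Cl2, −78 to 0 °C; aqueous work-up
Reagents that add atoms: none
Why: chelation-controlled ether cleavage, in which BCl3 bridges C4=O and the peri 5-OMe in a six-membered chelate and chloride removes only that methyl group, leaving the 7- and 4'-methyl ethers untouched at or below 0 °C.

Step 6
Reactants: 11 5-hydroxy-7-methoxy-3-(4-methoxyphenyl)-4H-chromen-4-one; 12 allyl bromide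
Product: 13 5-(allyloxy)-7-methoxy-3-(4-methoxyphenyl)-4H-chromen-4-one
Conditions: K2CO3, DMF, 60 °C
Reagents that add atoms: none
Why: Williamson etherification of the only free hydroxyl; warm DMF with K2CO3 overcomes the hydrogen bond of the 5-OH to C4=O without opening the pyranone ring.

Step 7
Reactants: 13 5-(allyloxy)-7-methoxy-3-(4-methoxyphenyl)-4H-chromen-4-one
Product: 15 6-allyl-5-hydroxy-7-methoxy-3-(4-methoxyphenyl)-4H-chromen-4-one, via Claisen dienone 14 (not isolated)
Conditions: N,N-diethylaniline, 200 °C, Ar
Reagents that add atoms: none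
Why: aromatic Claisen rearrangement, a [3,3] shift of the allyl group from O5 to C6, the only ortho carbon that carries hydrogen (the other is the ring-fusion carbon C4a), followed by enolisation of dienone 14 to the phenol, which is again hydrogen-bonded to C4=O.

Step 8
Reactants: 15 6-allyl-5-hydroxy-7-methoxy-3-(4-methoxyphenyl)-4H-chromen-4-one
Product: 16 6-allylgenistein (6-allyl-5,7-dihydroxy-3-(4-hydroxyphenyl)-4H-chromen-4-one)
Conditions: BBr3, CH2Cl2, −78 °C to rt; ice-water quench
Reagents that add atoms: none
Why: Lewis-acid cleavage of the two remaining aryl methyl ethers by BBr3 (aryloxyborane formation with loss of MeBr); a terminal allyl group on a phenol ring tolerates BBr3 at or below room temperature, and the cleavage is placed here because no allylic alcohol is present yet.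

Step 9
Reactants: 16 6-allylgenistein; 17 methacrolein
Product: 18 (E)-4-[5,7-dihydroxy-3-(4-hydroxyphenyl)-4-oxo-4H-chromen-6-yl]-2-methylbut-2-enal
Conditions: (H2IMes)(PCy3)Cl2Ru=CHPh (second-generation Grubbs catalyst, 5 mol%), 1,4-benzoquinone (10 mol%), excess 17, EtOAc, 50 °C
Reagents that add atoms: none
Why: olefin cross-metathesis of the terminal allyl alkene with an excess of the electron-poor 1,1-disubstituted partner, which does not homodimerise; the trisubstituted enal should form as the E isomer (CHO trans to the ArCH2 group) under thermodynamic control, which sets the side-chain geometry, and benzoquinone suppresses double-bond migration.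

Step 10
Reactants: 18 (E)-4-[5,7-dihydroxy-3-(4-hydroxyphenyl)-4-oxo-4H-chromen-6-yl]-2-methylbut-2-enal
Product: 19 5,7-dihydroxy-6-[(E)-4-hydroxy-3-methylbut-2-en-1-yl]-3-(4-hydroxyphenyl)-4H-chromen-4-one (target)
Conditions: NaBH4, CeCl3·7H2O, MeOH, −20 to 0 °C; aq. NH4Cl
Reagents that add atoms: none
Why: Luche reduction, in which 1,2-hydride delivery to the aldehyde is much faster than attack on the chromone, whose C4=O is a vinylogous ester hydrogen-bonded to 5-OH, so the allylic alcohol should form with the E double bond unchanged.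

Compound list
1 | 2-hydroxy-4,6-dimethoxybenzoic acid | COc1cc(O)c(C(=O)O)c(OC)c1 | starting material
2 | 2-acetoxy-4,6-dimethoxybenzoic acid | CC(=O)Oc1cc(OC)cc(OC)c1C(=O)O | intermediate
3 | 2-acetoxy-4,6-dimethoxybenzoyl chloride | CC(=O)Oc1cc(OC)cc(OC)c1C(Cl)=O | intermediate
4 | 4-methoxyphenylacetaldehyde | COc1ccc(CC=O)cc1 | starting material
5 | morpholine | C1COCCN1 | starting material
6 | (E)-4-[2-(4-methoxyphenyl)ethenyl]morpholine | COc1ccc(/C=C/N2CCOCC2)cc1 | intermediate
7 | (E)-1-(2-acetoxy-4,6-dimethoxyphenyl)-2-(4-methoxyphenyl)-3-(morpholin-4-yl)prop-2-en-1-one (enaminone acetate, not isolated; drawn E, the push–pull double bond isomerises freely) | CC(=O)Oc1cc(OC)cc(OC)c1C(=O)/C(=C/N1CCOCC1)c1ccc(OC)cc1 | intermediate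
8 | (E)-1-(2-hydroxy-4,6-dimethoxyphenyl)-2-(4-methoxyphenyl)-3-(morpholin-4-yl)prop-2-en-1-one (hydroxy enaminone, not isolated) | Oc1cc(OC)cc(OC)c1C(=O)/C(=C/N1CCOCC1)c1ccc(OC)cc1 | intermediate
9 | 5,7-dimethoxy-3-(4-methoxyphenyl)-2-(morpholin-4-yl)chroman-4-one (not isolated; racemic mixture of C2/C3 diastereomers, both centres lost on elimination) | COc1ccc(C2C(N3CCOCC3)Oc3cc(OC)cc(OC)c3C2=O)cc1 | intermediate
10 | genistein trimethyl ether, 5,7-dimethoxy-3-(4-methoxyphenyl)-4H-chromen-4-one | COc1ccc(-c2coc3cc(OC)cc(OC)c3c2=O)cc1 | intermediate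
11 | 5-hydroxy-7-methoxy-3-(4-methoxyphenyl)-4H-chromen-4-one | COc1ccc(-c2coc3cc(OC)cc(O)c3c2=O)cc1 | intermediate
12 | allyl bromide | C=CCBr | starting material
13 | 5-(allyloxy)-7-methoxy-3-(4-methoxyphenyl)-4H-chromen-4-one | C=CCOc1cc(OC)cc2occ(-c3ccc(OC)cc3)c(=O)c12 | intermediate
14 | 6-allyl-7-methoxy-3-(4-methoxyphenyl)-6H-chromene-4,5-dione (Claisen dienone, not isolated; racemic at C6, centre lost on enolisation) | C=CCC1C(=O)C2=C(C=C1OC)OC=C(C2=O)c1ccc(OC)cc1 | intermediate
15 | 6-allyl-5-hydroxy-7-methoxy-3-(4-methoxyphenyl)-4H-chromen-4-one | C=CCc1c(OC)cc2occ(-c3ccc(OC)cc3)c(=O)c2c1O | intermediate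
16 | 6-allylgenistein, 6-allyl-5,7-dihydroxy-3-(4-hydroxyphenyl)-4H-chromen-4-one | C=CCc1c(O)cc2occ(-c3ccc(O)cc3)c(=O)c2c1O | intermediate
17 | methacrolein | CC(=C)C=O | starting material
18 | (E)-4-[5,7-dihydroxy-3-(4-hydroxyphenyl)-4-oxo-4H-chromen-6-yl]-2-methylbut-2-enal | C/C(=C\Cc1c(O)cc2occ(-c3ccc(O)cc3)c(=O)c2c1O)C=O | intermediate
19 | 5,7-dihydroxy-6-[(E)-4-hydroxy-3-methylbut-2-en-1-yl]-3-(4-hydroxyphenyl)-4H-chromen-4-one | C/C(=C\Cc1c(O)cc2occ(-c3ccc(O)cc3)c(=O)c2c1O)CO | target

Total step count: 10
Longest linear sequence: 9 steps (1 → 2 → 3 → 10 → 11 → 13 → 15 → 16 → 18 → 19)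

Steps most likely to fail

Step 4. What may go wrong: slow C-acylation by the doubly ortho-substituted, electron-rich acid chloride, so that hydrolysis of the enamine or transfer of the acetyl group instead of the aroyl group competes. Fallback: set out from acid chloride 3 and make the C3–C4 bond with a benzyl organometallic, adding C2 afterwards as a one-carbon unit. Negishi-type acylation of 4-methoxybenzylzinc chloride with 3 under Pd(PPh3)4 catalysis in THF at rt should give 1-(2-acetoxy-4,6-dimethoxyphenyl)-2-(4-methoxyphenyl)ethanone F1. K2CO3 in MeOH should free 1-(2-hydroxy-4,6-dimethoxyphenyl)-2-(4-methoxyphenyl)ethanone F2. Heating F2 with N,N-dimethylformamide dimethyl acetal in toluene should give (E)-3-(dimethylamino)-1-(2-hydroxy-4,6-dimethoxyphenyl)-2-(4-methoxyphenyl)prop-2-en-1-one F3, which closes in the flask with loss of dimethylamine and rejoins the route at 10.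

Step 8. What may go wrong: acid-promoted attack on the allyl group during ether cleavage (hydrobromination, or ring closure of the allyl group onto a neighbouring phenol oxygen), or incomplete cleavage of the 7-methyl ether. Fallback: set out from 10 and remove all methyl groups before any alkene is present. BBr3 in CH2Cl2 should give genistein F4. MOMCl with iPr2NEt in CH2Cl2 should protect the two acidic phenols and leave the chelated 5-OH, giving 5-hydroxy-7-(methoxymethoxy)-3-[4-(methoxymethoxy)phenyl]-4H-chromen-4-one F5. Allyl bromide 12 with K2CO3 in DMF should give 5-(allyloxy)-7-(methoxymethoxy)-3-[4-(methoxymethoxy)phenyl]-4H-chromen-4-one F6. Claisen rearrangement in N,N-diethylaniline, through 6-allyl-7-(methoxymethoxy)-3-[4-(methoxymethoxy)phenyl]-6H-chromene-4,5-dione F7, should give 6-allyl-5-hydroxy-7-(methoxymethoxy)-3-[4-(methoxymethoxy)phenyl]-4H-chromen-4-one F8. HCl in MeOH at 50 °C should remove both acetals, which the terminal allyl group tolerates, and the route is rejoined at 16.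

Step 9. What may go wrong: catalyst deactivation or migration of the allyl double bond into conjugation in the presence of three free phenols, and poor solubility of the triol. Fallback: set out from 16 and mask the phenols as acetates through metathesis and reduction. Ac2O in pyridine should give 6-allylgenistein triacetate F9. Cross-metathesis with methacrolein 17 under (H2IMes)(PCy3)Cl2Ru=CHPh in CH2Cl2 should give the (E)-enal triacetate F10. NaBH4 with CeCl3·7H2O in MeOH should give the (E)-allylic alcohol triacetate F11. K2CO3 in MeOH at 0 °C to rt should remove the three aryl acetates, and the route is rejoined at target 19.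

Further compounds
F1 | step 4 | 1-(2-acetoxy-4,6-dimethoxyphenyl)-2-(4-methoxyphenyl)ethanone | CC(=O)Oc1cc(OC)cc(OC)c1C(=O)Cc1ccc(OC)cc1
F2 | step 4 | 1-(2-hydroxy-4,6-dimethoxyphenyl)-2-(4-methoxyphenyl)ethanone | COc1ccc(CC(=O)c2c(O)cc(OC)cc2OC)cc1
F3 | step 4 | (E)-3-(dimethylamino)-1-(2-hydroxy-4,6-dimethoxyphenyl)-2-(4-methoxyphenyl)prop-2-en-1-one | CN(C)/C=C(/C(=O)c1c(O)cc(OC)cc1OC)c1ccc(OC)cc1
F4 | step 8 | genistein, 5,7-dihydroxy-3-(4-hydroxyphenyl)-4H-chromen-4-one | Oc1ccc(-c2coc3cc(O)cc(O)c3c2=O)cc1
F5 | step 8 | 5-hydroxy-7-(methoxymethoxy)-3-[4-(methoxymethoxy)phenyl]-4H-chromen-4-one | COCOc1ccc(-c2coc3cc(OCOC)cc(O)c3c2=O)cc1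
F6 | step 8 | 5-(allyloxy)-7-(methoxymethoxy)-3-[4-(methoxymethoxy)phenyl]-4H-chromen-4-one | C=CCOc1cc(OCOC)cc2occ(-c3ccc(OCOC)cc3)c(=O)c12
F7 | step 8 | 6-allyl-7-(methoxymethoxy)-3-[4-(methoxymethoxy)phenyl]-6H-chromene-4,5-dione (racemic at C6) | C=CCC1C(=O)C2=C(C=C1OCOC)OC=C(C2=O)c1ccc(OCOC)cc1
F8 | step 8 | 6-allyl-5-hydroxy-7-(methoxymethoxy)-3-[4-(methoxymethoxy)phenyl]-4H-chromen-4-one | C=CCc1c(OCOC)cc2occ(-c3ccc(OCOC)cc3)c(=O)c2c1O
F9 | step 9 | 6-allylgenistein triacetate, 3-(4-acetoxyphenyl)-6-allyl-4-oxo-4H-chromene-5,7-diyl diacetate | C=CCc1c(OC(C)=O)cc2occ(-c3ccc(OC(C)=O)cc3)c(=O)c2c1OC(C)=O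
F10 | step 9 | 3-(4-acetoxyphenyl)-6-[(E)-3-methyl-4-oxobut-2-en-1-yl]-4-oxo-4H-chromene-5,7-diyl diacetate | C/C(=C\Cc1c(OC(C)=O)cc2occ(-c3ccc(OC(C)=O)cc3)c(=O)c2c1OC(C)=O)C=O
F11 | step 9 | 3-(4-acetoxyphenyl)-6-[(E)-4-hydroxy-3-methylbut-2-en-1-yl]-4-oxo-4H-chromene-5,7-diyl diacetate | C/C(=C\Cc1c(OC(C)=O)cc2occ(-c3ccc(OC(C)=O)cc3)c(=O)c2c1OC(C)=O)CO
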